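## Structural features

The target is a tricyclic sesquiterpenoid diester built on a cyclobutane (ring B: C5, C6, C7, C8). On one face C5 and C7 are bridged by the enone unit C4(=O)–C3H=C2(C1H3) (ring A, a bicyclo[3.1.1]heptenone); on the opposite face C6 and C8 are bridged by the chain C12(CH3)2–C11–C10–C9 (ring C, seven-membered when counted through C5 or C7). All four ring B carbons are contiguous stereocentres (5R, 6S, 7R, 8R; C8 is quaternary and carries a methyl group). Ring C adds two carbinol centres, C9 next to C8 and C11 next to quaternary C12, both R, trans to each other across C10, each esterified with 3-methylbutanoic acid. Fragile elements are the two secondary esters (base), the enone (reduction, conjugate addition), the doubly bridged cyclobutane (cationic rearrangement in strong acid) and every 1,3-dioxygenated ring C intermediate (retro-Claisen and retro-aldol cleavage). The real difficulty is not the four-membered ring as such but two bridges on opposite faces of it, two quaternary carbons (C8, C12) at the ring fusions, and an absolute configuration that rests only on the difference between C2 and C4 and on the two carbinols. The key step exploits latent symmetry: when C9 and C11 are carbonyl carbons and C2 and C4 are both acetyl carbons, the bicyclo[4.1.1]octane formed by rings B and C has a mirror plane through C6, C8 and C9–C12, so the acetyl groups on C5 and C7 are enantiotopic. Ring C also locks the cyclobutane pucker so that these two acetyl groups are pseudoaxial on the face opposite ring C, and an aldol condensation between them (forming C2=C3) closes ring A and fixes C5–C8 in one event.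

## Logic of the disconnections

27 ⇒ 26. The two acyl C–O bonds at O9 and O11 are cut. The esters are identical and are the most base-sensitive groups, so they are installed last from one acyl donor. This removes ten carbons and the only labile groups. The forward step must acylate two hindered secondary alcohols, each flanked by a quaternary carbon, without touching the enone.

26 ⇒ 24 (through 25). The C9–H and C11–H bonds are cut, returning both carbinols to ketones; C4 passes through the alcohol level in 25 and is restored by allylic oxidation. Both centres have the same environment (quaternary carbon on one side, C10 on the other) and the same descriptor, so one chiral reductant can set both. Two stereocentres disappear and ring C becomes locally symmetric, which is what allows a meso precursor. The forward step needs reagent control twice, because the substrate offers almost no facial bias, plus a chemoselective reoxidation at C4.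

24 ⇒ 22. The C2=C3 bond is cut (aldol condensation retron). This is the only bond whose removal makes the whole molecule meso. Ring A and all absolute stereochemistry disappear together. The forward step must distinguish two enantiotopic acetyl groups and close a strained bridged ring.

22 ⇒ 20 ⇒ 18. The C7 acetyl is traced to an isopropenyl group (C2=O to C2=CH2) and the C5 acetyl to a methyl ester (C4–C3 cut). Two methyl ketones cannot coexist with the base that closes ring C, whereas an alkene and an ester are inert there. The forward steps need an ester-to-methyl-ketone conversion that does not over-add in the presence of the dione, and an alkene cleavage that spares the dione.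

18 ⇒ 17. The C10–C11 bond is cut (Claisen retron of the 1,3-dione). It is the only ring C bond between two carbonyls, and cutting it reduces the bicycle to a monocyclic cyclobutane. The forward step is a seven-membered closure onto an α-quaternary ester across cis-1,3 positions, and it requires the C4 ester to be trans to the C8 acetyl so that it cannot compete.

17 ⇒ 15 ⇒ 12. After functional-group interchange at C9 (through 16), the ring B bond C5–C8 is cut and C4–C8 reconnected (ring-contraction retron). A tetrasubstituted cyclobutane is easier to assemble as a cyclopentanone, and C5 becomes an equilibratable ester α-carbon. The forward step needs a concerted rearrangement with retention at C8 and a thermodynamic correction at C5.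

12 ⇒ 10 ⇒ 8 + 9. The diazo group is removed, then the C6–C12 bond is cut (Michael retron: C12 α to an ester, C6 β to the C4 ketone). This detaches 9 and the quaternary carbon C12. The forward step must add 1,4 rather than 1,2 and anti to the C7 substituent.

8 ⇒ 6 ⇒ 5 ⇒ 1 + 2 + 3. The C5=C6 unsaturation and the silyl ether are removed, then C7–C2 and C8–C9 are cut (conjugate addition with enolate trapping). The vicinal C7/C8 pattern maps directly onto 1. The forward step must make a quaternary carbon by aldol addition anti to the new C7 substituent and avoid retro-aldol cleavage.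

## Other disconnections considered

Alternative 1: The cut is the ring B bond C5–C8, traced back to a C4–C8 bond of a cyclopentanone that already carries the absolute configuration. In the forward sense the enantioenriched diazo ketone A2 would be photolysed in methanol; N2 is lost, C8 migrates from C4 to C5, and base equilibration at C5 would give the all-trans diester A1, which already holds C9 as an R-configured silyl ether.
- In its favour: the rearrangement of a cyclic diazo ketone is concerted and carries cyclopentanone stereochemistry into the cyclobutane without loss. The chosen route uses the same contraction in racemic form (12 to 15), so on the construction of ring B the two plans are equal.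
- Where it is better: once A1 is enantioenriched, ring A can be closed by any achiral aldol protocol, so nothing depends on an enantioselective closure of a strained ring.
- Against it here: the absolute configuration would have to enter in the first C–C bond formation, an enantioselective conjugate addition of an alkenyl nucleophile to the α-substituted enone 1 (a demanding case), or by resolution. It would then have to survive a dozen steps through retro-aldol- and retro-Michael-prone intermediates. The C9 configuration of A1 has no lasting value if ring C is closed by a Claisen condensation, which needs the C9 ketone.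
- Comparison: structurally the same intermediates; mechanistically substrate control from step 1 versus catalyst control at step 12; in step count about level, but without the use of racemic and meso material.

Alternative 2: The cut removes C6–C12 and C8–C9 together, so that ring C is peeled off a bicyclobutane in which C6 and C8 are bonded directly. Forward, the tertiary α-keto radical from the bromo ynone A5 would add to the unsubstituted bridgehead C6 of the methyl-substituted bicyclobutane ketal A4. The central C6–C8 bond would break, and the tertiary cyclobutyl radical at C8 would close onto the alkyne terminus C9, giving after hydrogen-atom transfer the Cs-symmetric cycloheptenone ketal A3.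
- In its favour: both quaternary carbons, ring C and the 1,3-cis topology of ring B would arise in one strain-driven operation, with no epimerisable centre. A3 is still meso, so a late desymmetrisation stays possible.
- Where it is better: in convergence and in the number of steps to a tricyclic skeleton.
- Against it here: A4 is an acid-sensitive strained hydrocarbon needing its own synthesis. The second radical step is a slow seven-membered closure competing with atom transfer to the C8 radical. A3 is further from the target in oxidation pattern than 24: C9=C10 must become a C9 carbinol, the ring A oxygen sits on C3 instead of C4, and the C2 methyl is missing.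
- Comparison: a polar closure with close analogy is traded for a radical cascade without one; the steps saved before A3 would probably be spent after it, and an enantio-determining event (a desymmetrising carbonyl transposition with methylation) would still have to be devised.

Key step: step 12

## Remarks and assumptions

- Atom labels C1–C12 as defined under "Structural features" are used for every compound.
- Compounds 4–21 are racemic and are drawn as the enantiomer that maps onto the target. Compounds 5–16 are carried as mixtures of the two C9 epimers, which converge in step 8. Compound 22 is meso.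
- Correction: the full constitution of the key-step precursor is 7,8-diacetyl-1,5,5-trimethylbicyclo[4.1.1]octane-2,4-dione; a name without the three methyl groups would not describe 22.
- Correction: a seven-membered 1,3-dione flanked by two quaternary carbons is planned for as the diketo tautomer, acidic at C10, not as an enol. Its passivity in step 12 is attributed to steric shielding of C9 and C11 and to the acid co-catalyst.
- Design of the precursor: only the diastereomer of 22 with both acetyl groups on the face opposite ring C is meso and can bridge. C5 is therefore fixed by thermodynamic equilibration of a methyl ester at the monocyclic stage (step 6). Trapping the ketene with an amine would leave the kinetic C5 configuration in a carboxamide that cannot be equilibrated under mild conditions. The ester becomes the acetyl group only after ring C is closed.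
- Assumption: the sense of induction of the cinchona-derived amine in step 12 cannot be carried over from acyclic diketones. The pseudoenantiomer that selects the C5 acetyl as donor is fixed in a first screen.

## Route

Step 1
Reactants: 1 2-methylcyclopent-2-en-1-one; 2 isopropenylmagnesium bromide; 3 acetaldehyde
Product: 5 rac-2-(1-hydroxyethyl)-2-methyl-3-(prop-1-en-2-yl)cyclopentan-1-one (ring methyl cis to isopropenyl; both C9 epimers), via magnesium enolate 4 (not isolated)
Conditions: 2, CuBr·SMe2 (10 mol %), THF, −78 → −40 °C; then 3, −78 °C; aq NH4Cl, −78 °C
Reagents that add atoms: none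
Why: Copper-catalysed conjugate addition of the alkenyl Grignard reagent gives a regiodefined tetrasubstituted enolate that is trapped by aldol addition (three-component coupling). The aldehyde approaches C8 anti to the new C7 substituent, so the hydroxyethyl group should end trans to isopropenyl and the methyl cis to it; the C9 configuration is irrelevant because C9 is oxidised in step 8.

Step 2
Reactants: 5 rac-2-(1-hydroxyethyl)-2-methyl-3-(prop-1-en-2-yl)cyclopentan-1-one
Product: 6 rac-2-[1-(tert-butyldimethylsilyloxy)ethyl]-2-methyl-3-(prop-1-en-2-yl)cyclopentan-1-one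
Conditions: TBSOTf, 2,6-lutidine, CH2Cl2, −78 → 0 °C
Reagents that add atoms: tert-butyldimethylsilyl trifluoromethanesulfonate, CC(C)(C)[Si](C)(C)OS(=O)(=O)C(F)(F)F
Why: Silylation of a hindered secondary alcohol with the silyl triflate; the ether blocks retro-aldol cleavage of the β-hydroxy ketone during the basic steps 3–5.

Step 3
Reactants: 6 rac-2-[1-(tert-butyldimethylsilyloxy)ethyl]-2-methyl-3-(prop-1-en-2-yl)cyclopentan-1-one
Product: 8 rac-5-[1-(tert-butyldimethylsilyloxy)ethyl]-5-methyl-4-(prop-1-en-2-yl)cyclopent-2-en-1-one, via silyl enol ether 7 (not isolated)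
Conditions: LiN(iPr)2, THF, −78 °C; TMSCl; then Pd(OAc)2, MeCN, rt
Reagents that add atoms: none
Why: Saegusa–Ito oxidation; C8 is quaternary, so only C5 can be enolised and the C5=C6 enone is the only possible regioisomer.

Step 4
Reactants: 8 rac-5-[1-(tert-butyldimethylsilyloxy)ethyl]-5-methyl-4-(prop-1-en-2-yl)cyclopent-2-en-1-one; 9 methyl isobutyrate
Product: 10 rac-methyl 2-{3-[1-(tert-butyldimethylsilyloxy)ethyl]-3-methyl-4-oxo-2-(prop-1-en-2-yl)cyclopentyl}-2-methylpropanoate (ester side chain on C6 trans to isopropenyl on C7)
Conditions: 9, LiN(iPr)2, THF, −78 °C; then 8, −78 → 0 °C; aq NH4Cl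
Reagents that add atoms: none
Why: Michael addition of the lithium ester enolate; 1,2-addition to a carbonyl flanked by quaternary C8 is reversible and disfavoured. The nucleophile should enter C6 anti to the adjacent C7 isopropenyl group (trans-selective addition to a 4-substituted cyclopentenone), forming C6–C12 and quaternary C12.

Step 5
Reactants: 10 rac-methyl 2-{3-[1-(tert-butyldimethylsilyloxy)ethyl]-3-methyl-4-oxo-2-(prop-1-en-2-yl)cyclopentyl}-2-methylpropanoate
Product: 12 rac-methyl 2-{5-diazo-3-[1-(tert-butyldimethylsilyloxy)ethyl]-3-methyl-4-oxo-2-(prop-1-en-2-yl)cyclopentyl}-2-methylpropanoate, via trifluoroacetyl ketone 11 (not isolated)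
Conditions: LiN(SiMe3)2, THF, −78 °C; CF3CO2CH2CF3; then MsN3, Et3N, H2O, MeCN, rt
Reagents that add atoms: methanesulfonyl azide, CS(=O)(=O)N=[N+]=[N-]
Why: Detrifluoroacetylative diazo transfer (Regitz-type transfer to an activated ketone); C5 is the only enolisable position, so the diazo group can only go there.

Step 6
Reactants: 12 rac-methyl 2-{5-diazo-3-[1-(tert-butyldimethylsilyloxy)ethyl]-3-methyl-4-oxo-2-(prop-1-en-2-yl)cyclopentyl}-2-methylpropanoate
Product: 15 rac-methyl 2-[1-(tert-butyldimethylsilyloxy)ethyl]-4-(1-methoxy-2-methyl-1-oxopropan-2-yl)-2-methyl-3-(prop-1-en-2-yl)cyclobutane-1-carboxylate (all vicinal ring substituents trans), via ketene 13 (not isolated), via C5-epimeric ester 14 (not isolated)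
Conditions: hν (365 nm LED), MeOH, rt; then NaOMe (0.5 equiv), MeOH, 50 °C
Reagents that add atoms: methanol, CO
Why: Photochemical Wolff rearrangement; the cyclic diazo ketone is locked s-cis, so N2 loss and migration of C8 from C4 to C5 are concerted with retention at C8, and methanol captures the ketene. Kinetic protonation from the less hindered face (that of the C8 methyl) is expected to give the C5 epimer, which methoxide equilibrates to the isomer with the ring ester trans to both neighbours.

Step 7
Reactants: 15 rac-methyl 2-[1-(tert-butyldimethylsilyloxy)ethyl]-4-(1-methoxy-2-methyl-1-oxopropan-2-yl)-2-methyl-3-(prop-1-en-2-yl)cyclobutane-1-carboxylate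
Product: 16 rac-methyl 2-(1-hydroxyethyl)-4-(1-methoxy-2-methyl-1-oxopropan-2-yl)-2-methyl-3-(prop-1-en-2-yl)cyclobutane-1-carboxylate
Conditions: HF·pyridine, pyridine, THF, 0 °C → rt
Reagents that add atoms: none
Why: Fluoride cleavage of the silyl ether under non-basic conditions, so that no alkoxide can attack either ester.

Step 8
Reactants: 16 rac-methyl 2-(1-hydroxyethyl)-4-(1-methoxy-2-methyl-1-oxopropan-2-yl)-2-methyl-3-(prop-1-en-2-yl)cyclobutane-1-carboxylate
Product: 17 rac-methyl 2-acetyl-4-(1-methoxy-2-methyl-1-oxopropan-2-yl)-2-methyl-3-(prop-1-en-2-yl)cyclobutane-1-carboxylate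
Conditions: Dess–Martin periodinane [1,1,1-triacetoxy-1,1-dihydro-1,2-benziodoxol-3(1H)-one], NaHCO3, CH2Cl2, rt
Reagents that add atoms: none
Why: Dess–Martin oxidation of the secondary alcohol; both C9 epimers converge on one methyl ketone.

Step 9
Reactants: 17 rac-methyl 2-acetyl-4-(1-methoxy-2-methyl-1-oxopropan-2-yl)-2-methyl-3-(prop-1-en-2-yl)cyclobutane-1-carboxylate
Product: 18 rac-methyl 1,5,5-trimethyl-2,4-dioxo-8-(prop-1-en-2-yl)bicyclo[4.1.1]octane-7-carboxylate (ester and isopropenyl cis to each other, both anti to the C2–C5 bridge)
Conditions: LiN(SiMe3)2 (2.5 equiv), THF (0.01 M), −78 → 0 °C; aq HCl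
Reagents that add atoms: none
Why: Intramolecular Claisen (Dieckmann-type) condensation; the methyl ketone is the only kinetically accessible acid, its enolate carbon C10 attacks the C11 ester held cis-1,3 to it on ring B, and deprotonation of the 1,3-dione product pulls the equilibrium. The C4 ester is trans to the acetyl group on the neighbouring ring carbon and cannot be reached intramolecularly.

Step 10
Reactants: 18 rac-methyl 1,5,5-trimethyl-2,4-dioxo-8-(prop-1-en-2-yl)bicyclo[4.1.1]octane-7-carboxylate
Product: 20 rac-7-acetyl-1,5,5-trimethyl-8-(prop-1-en-2-yl)bicyclo[4.1.1]octane-2,4-dione, via N-methoxy-N-methylamide 19 (not isolated)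
Conditions: MeNH(OMe)·HCl (1.5 equiv), iPrMgCl (4.0 equiv), THF, −20 → 0 °C; then MeMgBr (3 equiv), 0 °C → rt; aq NH4Cl
Reagents that add atoms: methylmagnesium bromide, C[Mg]Br
Why: Magnesium-amide aminolysis of the ester followed by Grignard addition to the N-methoxy-N-methylamide, whose chelated tetrahedral adduct stops at the ketone stage. The first equivalent of base turns the ring C dione into its magnesium diketonate, which shields both ring ketones.

Step 11
Reactants: 20 rac-7-acetyl-1,5,5-trimethyl-8-(prop-1-en-2-yl)bicyclo[4.1.1]octane-2,4-dione
Product: 22 meso-7,8-diacetyl-1,5,5-trimethylbicyclo[4.1.1]octane-2,4-dione (both acetyl groups anti to the C2–C5 bridge), via ozonide 21 (not isolated)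
Conditions: O3, CH2Cl2, −78 °C; then PPh3, −78 °C → rt
Reagents that add atoms: ozone, [O-][O+]=O
Why: Ozonolysis of the 1,1-disubstituted alkene with reductive work-up; the conditions are neutral, so C5 and C7 are not epimerised and the diketo form of ring C is not attacked.

Step 12
Reactants: 22 meso-7,8-diacetyl-1,5,5-trimethylbicyclo[4.1.1]octane-2,4-dione
Product: 24 (1R,2R,7S,8R)-2,6,6,9-tetramethyltricyclo[5.4.0.0(2,8)]undec-9-ene-3,5,11-trione (5R,6S,7R,8R in the atom labels used here), via ketol 23 (not isolated)
Conditions: 9-amino-9-deoxy-epi-quinine or 9-amino-9-deoxy-epi-quinidine (20 mol %, pseudoenantiomer giving 24), AcOH (60 mol %), toluene, rt → 40 °C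
Reagents that add atoms: none
Why: This is an amine-catalysed intramolecular aldol condensation in its desymmetrising form: the primary amine condenses with one acetyl group, the enamine carbon C3 adds to the carbonyl carbon C2 of the other acetyl group, and the catalyst-bound ketol 23 loses water across C2–C3 before hydrolysis releases the enone and the amine. The closest known reaction type is the primary-amine/acid-catalysed cyclodehydration of 4-substituted heptane-2,6-diones to 5-substituted 3-methylcyclohex-2-enones; 22 is such a dione whose central three carbons belong to ring B. Ring A closes in a 6-(enolendo)-exo-trig mode through a six-membered transition state. No bond to a stereocentre is formed: C5, C6, C7 and C8 become 5R,6S,7R,8R solely through which enantiotopic acetyl group acts as enamine donor (the C5 acetyl is required), and that choice is made by the chiral amine. The step needs group selectivity between the two acetyl groups, site selectivity for the methyl over the ring α-carbon, and chemoselectivity against ring C. The substrate secures these because it is Cs symmetric (no substrate bias to overcome), because ring C locks both acetyl groups pseudoaxial on the same face and close to bonding distance, because an enamine towards C5 or C7 can only epimerise reversibly, and because C9 and C11 are each shielded by a quaternary carbon while C10 cannot reach an acetyl carbonyl. Dehydration can only give C2=C3, since the alternative would place a double bond at bridgehead C7.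

Step 13
Reactants: 24 (1R,2R,7S,8R)-2,6,6,9-tetramethyltricyclo[5.4.0.0(2,8)]undec-9-ene-3,5,11-trione
Product: 25 (5R,6S,7R,8R,9R,11R)-triol: the tricyclic core of 24 with hydroxyl groups at C4 (either epimer), C9 and C11 and the C2=C3 alkene retained
Conditions: (S)-2-methyl-CBS-oxazaborolidine [(S)-1-methyl-3,3-diphenyltetrahydro-1H,3H-pyrrolo[1,2-c][1,3,2]oxazaborole] (0.5 equiv), catecholborane (4 equiv), toluene/CH2Cl2, −78 → −20 °C; MeOH, then aq NaOH
Reagents that add atoms: none
Why: Corey–Bakshi–Shibata reduction; each ring C ketone has a quaternary carbon as the large and C10 as the small substituent, so the (S)-oxazaborolidine should deliver hydride to give R at both C9 and C11, which is the trans-diol. The enone is reduced 1,2 as well, and catecholborane is chosen because it does not hydroborate C2=C3.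

Step 14
Reactants: 25 (5R,6S,7R,8R,9R,11R)-triol
Product: 26 (1R,2S,4R,6R,7R,8R)-4,6-dihydroxy-3,3,7,11-tetramethyltricyclo[5.4.0.0(2,8)]undec-10-en-9-one (5R,6S,7R,8R,9R,11R in the atom labels used here)
Conditions: MnO2 (excess), CH2Cl2, rt
Reagents that add atoms: none
Why: Chemoselective oxidation of the allylic alcohol by activated MnO2; the saturated carbinols at C9 and C11 are not oxidised and both C4 epimers give the same enone.

Step 15
Reactants: 26 (1R,2S,4R,6R,7R,8R)-4,6-dihydroxy-3,3,7,11-tetramethyltricyclo[5.4.0.0(2,8)]undec-10-en-9-one
Product: 27 (1R,2R,3R,5R,7S,8R)-2,6,6,9-tetramethyl-11-oxotricyclo[5.4.0.0(2,8)]undec-9-ene-3,5-diyl bis(3-methylbutanoate) (CNP0192813.1)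
Conditions: (Me2CHCH2CO)2O, 4-(dimethylamino)pyridine, Et3N, CH2Cl2, rt → 40 °C
Reagents that add atoms: 3-methylbutanoic anhydride, CC(C)CC(=O)OC(=O)CC(C)C
Why: Acylation of both secondary alcohols under nucleophilic catalysis by 4-(dimethylamino)pyridine; no stereocentre is touched and the enone is inert.

## Compound list

1 | 2-methylcyclopent-2-en-1-one | CC1=CCCC1=O | starting material
2 | isopropenylmagnesium bromide | CC(=C)[Mg]Br | starting material
3 | acetaldehyde | CC=O | starting material
4 | bromomagnesium enolate of rac-2-methyl-3-(prop-1-en-2-yl)cyclopentan-1-one | CC1=C(O[Mg]Br)CC[C@@H]1C(C)=C | intermediate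
5 | rac-2-(1-hydroxyethyl)-2-methyl-3-(prop-1-en-2-yl)cyclopentan-1-one (methyl cis to isopropenyl; C9 epimers) | O=C1CC[C@H](C(C)=C)[C@@]1(C)C(C)O | intermediate
6 | rac-2-[1-(tert-butyldimethylsilyloxy)ethyl]-2-methyl-3-(prop-1-en-2-yl)cyclopentan-1-one | O=C1CC[C@H](C(C)=C)[C@@]1(C)C(C)O[Si](C)(C)C(C)(C)C | intermediate
7 | trimethylsilyl enol ether of 6 (C4–O–Si, C4=C5) | C[Si](C)(C)OC1=CC[C@H](C(C)=C)[C@@]1(C)C(C)O[Si](C)(C)C(C)(C)C | intermediate
8 | rac-5-[1-(tert-butyldimethylsilyloxy)ethyl]-5-methyl-4-(prop-1-en-2-yl)cyclopent-2-en-1-one | O=C1C=C[C@H](C(C)=C)[C@@]1(C)C(C)O[Si](C)(C)C(C)(C)C | intermediate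
9 | methyl isobutyrate | CC(C)C(=O)OC | starting material
10 | rac-methyl 2-{3-[1-(tert-butyldimethylsilyloxy)ethyl]-3-methyl-4-oxo-2-(prop-1-en-2-yl)cyclopentyl}-2-methylpropanoate | O=C1C[C@@H](C(C)(C)C(=O)OC)[C@H](C(C)=C)[C@@]1(C)C(C)O[Si](C)(C)C(C)(C)C | intermediate
11 | 5-trifluoroacetyl derivative of 10 (trifluoroacetyl on C5) | O=C1C(C(=O)C(F)(F)F)[C@@H](C(C)(C)C(=O)OC)[C@H](C(C)=C)[C@@]1(C)C(C)O[Si](C)(C)C(C)(C)C | intermediate
12 | rac-methyl 2-{5-diazo-3-[1-(tert-butyldimethylsilyloxy)ethyl]-3-methyl-4-oxo-2-(prop-1-en-2-yl)cyclopentyl}-2-methylpropanoate | O=C1C(=[N+]=[N-])[C@@H](C(C)(C)C(=O)OC)[C@H](C(C)=C)[C@@]1(C)C(C)O[Si](C)(C)C(C)(C)C | intermediate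
13 | rac-methyl 2-{3-[1-(tert-butyldimethylsilyloxy)ethyl]-3-methyl-4-(oxomethylidene)-2-(prop-1-en-2-yl)cyclobutyl}-2-methylpropanoate (ketene) | O=C=C1[C@@H](C(C)(C)C(=O)OC)[C@H](C(C)=C)[C@@]1(C)C(C)O[Si](C)(C)C(C)(C)C | intermediate
14 | C5 epimer of 15 (ring ester cis to the substituents on C6 and C8) | COC(=O)[C@H]1[C@@H](C(C)(C)C(=O)OC)[C@H](C(C)=C)[C@@]1(C)C(C)O[Si](C)(C)C(C)(C)C | intermediate
15 | rac-methyl 2-[1-(tert-butyldimethylsilyloxy)ethyl]-4-(1-methoxy-2-methyl-1-oxopropan-2-yl)-2-methyl-3-(prop-1-en-2-yl)cyclobutane-1-carboxylate (all vicinal pairs trans) | COC(=O)[C@@H]1[C@@H](C(C)(C)C(=O)OC)[C@H](C(C)=C)[C@@]1(C)C(C)O[Si](C)(C)C(C)(C)C | intermediate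
16 | rac-methyl 2-(1-hydroxyethyl)-4-(1-methoxy-2-methyl-1-oxopropan-2-yl)-2-methyl-3-(prop-1-en-2-yl)cyclobutane-1-carboxylate | COC(=O)[C@@H]1[C@@H](C(C)(C)C(=O)OC)[C@H](C(C)=C)[C@@]1(C)C(C)O | intermediate
17 | rac-methyl 2-acetyl-4-(1-methoxy-2-methyl-1-oxopropan-2-yl)-2-methyl-3-(prop-1-en-2-yl)cyclobutane-1-carboxylate | COC(=O)[C@@H]1[C@@H](C(C)(C)C(=O)OC)[C@H](C(C)=C)[C@@]1(C)C(C)=O | intermediate
18 | rac-methyl 1,5,5-trimethyl-2,4-dioxo-8-(prop-1-en-2-yl)bicyclo[4.1.1]octane-7-carboxylate | COC(=O)[C@@H]1[C@@H]2[C@H](C(C)=C)[C@@]1(C)C(=O)CC(=O)C2(C)C | intermediate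
19 | rac-N-methoxy-N,1,5,5-tetramethyl-2,4-dioxo-8-(prop-1-en-2-yl)bicyclo[4.1.1]octane-7-carboxamide | CON(C)C(=O)[C@@H]1[C@@H]2[C@H](C(C)=C)[C@@]1(C)C(=O)CC(=O)C2(C)C | intermediate
20 | rac-7-acetyl-1,5,5-trimethyl-8-(prop-1-en-2-yl)bicyclo[4.1.1]octane-2,4-dione | CC(=O)[C@@H]1[C@@H]2[C@H](C(C)=C)[C@@]1(C)C(=O)CC(=O)C2(C)C | intermediate
21 | rac-7-acetyl-1,5,5-trimethyl-8-(3-methyl-1,2,4-trioxolan-3-yl)bicyclo[4.1.1]octane-2,4-dione (ozonide) | CC(=O)[C@@H]1[C@@H]2[C@H](C3(C)OCOO3)[C@@]1(C)C(=O)CC(=O)C2(C)C | intermediate
22 | meso-7,8-diacetyl-1,5,5-trimethylbicyclo[4.1.1]octane-2,4-dione (both acetyl groups anti to the C2–C5 bridge) | CC(=O)[C@@H]1[C@@H]2[C@H](C(C)=O)[C@@]1(C)C(=O)CC(=O)C2(C)C | intermediate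
23 | ketol: tricyclic aldol adduct with tertiary hydroxyl and methyl on C2, C4 ketone and ring C 9,11-dione (formed bound to the catalyst) | CC1(O)CC(=O)[C@@H]2[C@@H]3[C@H]1[C@@]2(C)C(=O)CC(=O)C3(C)C | intermediate
24 | (1R,2R,7S,8R)-2,6,6,9-tetramethyltricyclo[5.4.0.0(2,8)]undec-9-ene-3,5,11-trione | CC1=CC(=O)[C@@H]2[C@@H]3[C@H]1[C@@]2(C)C(=O)CC(=O)C3(C)C | intermediate
25 | (5R,6S,7R,8R,9R,11R)-triol: core of 24 with hydroxyl groups at C4 (either epimer), C9 and C11 | CC1=CC(O)[C@@H]2[C@@H]3[C@H]1[C@@]2(C)[C@H](O)C[C@@H](O)C3(C)C | intermediate
26 | (1R,2S,4R,6R,7R,8R)-4,6-dihydroxy-3,3,7,11-tetramethyltricyclo[5.4.0.0(2,8)]undec-10-en-9-one | CC1=CC(=O)[C@@H]2[C@@H]3[C@H]1[C@@]2(C)[C@H](O)C[C@@H](O)C3(C)C | intermediate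
27 | (1R,2R,3R,5R,7S,8R)-2,6,6,9-tetramethyl-11-oxotricyclo[5.4.0.0(2,8)]undec-9-ene-3,5-diyl bis(3-methylbutanoate) | CC1=CC(=O)[C@@H]2[C@@H]3[C@H]1[C@@]2(C)[C@H](OC(=O)CC(C)C)C[C@@H](OC(=O)CC(C)C)C3(C)C | target

## Step count and least certain steps

Total step count: 15. Longest linear sequence: 15 steps from 1 (the route is linear; 2, 3 and 9 enter as building blocks).

Step 12 (key step). The most likely failure is slow or thermodynamically marginal ring closure, because forming the bicyclo[3.1.1]heptenone adds strain to an already bridged cyclobutane. The catalyst would then rest at the ketol stage or the aldol would revert. A slow catalytic path also leaves room for unselective background closure and for gradual catalyst loss by condensation with the acidic ring C dione, so conversion or enantioselectivity would suffer. Fallback (absolute configuration taken from the reduction instead of the aldol): setting out from 22, ring A is closed with pyrrolidinium acetate in toluene under azeotropic removal of water (Dean–Stark trap), which should give 24 together with its mirror image, ent-enone dione F1. The conditions of step 13 then convert this racemate into 25 and the diastereomeric triol F2 (the same 9R,11R carbinols on the mirror-image core). Step 14 gives 26 and the diastereomeric enone diol F3, which are separated by chromatography, and the route is rejoined at 26 at the cost of half the material.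

Step 9. The most likely failure is that the strained seven-membered closure onto an α-quaternary ester is outrun by intermolecular acylation at the less hindered C4 ester, or by base-induced epimerisation at C5 followed by a fast five-membered closure onto that ester. Fallback: setting out from 17, saponification with LiOH in THF/H2O at rt should select the ring ester (the C11 ester is α-quaternary) and give keto acid F4. LiN(SiMe3)2 (3.5 equiv) then closes ring C while C4 is an inert lithium carboxylate, giving dione acid F5. MeLi (excess, THF, 0 °C, inverse acidic quench) converts the carboxylate directly into the methyl ketone, and the route is rejoined at 20, which also bypasses step 10.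

Step 13. The most likely failure is loss of catalyst control in the second hydride transfer once the first carbinol carries a boron alkoxide, or consumption of hydride by enol borate formation at C10, giving mixtures of diol diastereomers. Fallback: setting out from 24, the same oxazaborolidine with about two equivalents of catecholborane at −78 °C is stopped after C4 and one ring C ketone are reduced. This gives hydroxy ketone F6 (9R-hydroxy, C11 ketone) and/or hydroxy ketone F7 (11R-hydroxy, C9 ketone). Me4NBH(OAc)3 in AcOH/MeCN at −20 °C then delivers hydride intramolecularly from the existing carbinol oxygen, which in a ring places the new hydroxyl trans, so both regioisomers should converge on 25.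

Step 4. The most likely failure is 1,2-addition or proton abstraction at C7 by the basic lithium enolate competing with conjugate addition, or attack on the face syn to the isopropenyl group because the C8 side chain crowds the other face. Fallback: setting out from 9, LiN(iPr)2 and TMSCl give silyl ketene acetal F8, which is added to 8 under Mukaiyama–Michael conditions (TiCl4, CH2Cl2, −78 °C). The neutral nucleophile cannot deprotonate the enone, and aqueous work-up returns the route at 10.

Step 10. The most likely failure is incomplete aminolysis at the hindered ring ester, or Grignard addition to a ring C carbonyl that escaped enolisation. Fallback: setting out from 18, Me3SiCH2Li (excess, THF, 0 °C → rt) adds once to the ester, because the resulting α-silyl ketone F9 is enolised as it forms. Methanolysis (MeOH, KF) removes silicon and returns the route at 20.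

## Further compounds

F1 | step 12 | ent-enone dione, (5S,6R,7S,8S) enantiomer of 24 | CC1=CC(=O)[C@H]2[C@H]3[C@@H]1[C@]2(C)C(=O)CC(=O)C3(C)C
F2 | step 12 | diastereomeric triol, (5S,6R,7S,8S,9R,11R), C4 either epimer | CC1=CC(O)[C@H]2[C@H]3[C@@H]1[C@]2(C)[C@H](O)C[C@@H](O)C3(C)C
F3 | step 12 | diastereomeric enone diol, (5S,6R,7S,8S,9R,11R) | CC1=CC(=O)[C@H]2[C@H]3[C@@H]1[C@]2(C)[C@H](O)C[C@@H](O)C3(C)C
F4 | step 9 | rac-2-acetyl-4-(1-methoxy-2-methyl-1-oxopropan-2-yl)-2-methyl-3-(prop-1-en-2-yl)cyclobutane-1-carboxylic acid (keto acid) | OC(=O)[C@@H]1[C@@H](C(C)(C)C(=O)OC)[C@H](C(C)=C)[C@@]1(C)C(C)=O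
F5 | step 9 | rac-1,5,5-trimethyl-2,4-dioxo-8-(prop-1-en-2-yl)bicyclo[4.1.1]octane-7-carboxylic acid (dione acid) | OC(=O)[C@@H]1[C@@H]2[C@H](C(C)=C)[C@@]1(C)C(=O)CC(=O)C2(C)C
F6 | step 13 | (5R,6S,7R,8R,9R)-4,9-dihydroxy 11-ketone (C4 either epimer) | CC1=CC(O)[C@@H]2[C@@H]3[C@H]1[C@@]2(C)[C@H](O)CC(=O)C3(C)C
F7 | step 13 | (5R,6S,7R,8R,11R)-4,11-dihydroxy 9-ketone (C4 either epimer) | CC1=CC(O)[C@@H]2[C@@H]3[C@H]1[C@@]2(C)C(=O)C[C@@H](O)C3(C)C
F8 | step 4 | 1-methoxy-2-methyl-1-(trimethylsilyloxy)prop-1-ene (silyl ketene acetal) | COC(O[Si](C)(C)C)=C(C)C
F9 | step 10 | rac-1,5,5-trimethyl-8-(prop-1-en-2-yl)-7-[(trimethylsilyl)acetyl]bicyclo[4.1.1]octane-2,4-dione (α-silyl ketone) | C[Si](C)(C)CC(=O)[C@@H]1[C@@H]2[C@H](C(C)=C)[C@@]1(C)C(=O)CC(=O)C2(C)C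
A1 | alternative 1 | all-trans cyclobutane diester, single enantiomer with (R)-C9 silyl ether | COC(=O)[C@@H]1[C@@H](C(C)(C)C(=O)OC)[C@H](C(C)=C)[C@@]1(C)[C@@H](C)O[Si](C)(C)C(C)(C)C
A2 | alternative 1 | enantioenriched α-diazo cyclopentanone with (R)-C9 silyl ether | O=C1C(=[N+]=[N-])[C@@H](C(C)(C)C(=O)OC)[C@H](C(C)=C)[C@@]1(C)[C@@H](C)O[Si](C)(C)C(C)(C)C
A3 | alternative 2 | Cs-symmetric tricyclic cycloheptenone ethylene ketal (C9=C10, C11 ketone, ketal at C3) | C1C5(OCCO5)C[C@@H]2[C@@H]3[C@H]1[C@@]2(C)C=CC(=O)C3(C)C
A4 | alternative 2 | 1-methyltricyclo[4.1.0.0(2,7)]heptan-4-one ethylene ketal (Cs; ring fusion fixed by the framework) | CC12C3C1C2CC4(OCCO4)C3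
A5 | alternative 2 | 4-bromo-4-methylpent-1-yn-3-one | CC(C)(Br)C(=O)C#C
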